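Atom labels used throughout: ring A is the benzoate ring (C1 ester carbon, C2 phenol, C4 methyl, C6 ether carbon); ring B is the benzyl alcohol ring (C1' ether carbon, C2' hydroxymethyl carbon, C4' methoxy carbon, C6' prenyloxy carbon).

## Analysis of the target

The target 19 is a diaryl ether with no stereocentre. Ring A is a methyl salicylate carrying the ester at C1, a hydrogen-bonded phenol at C2, a methyl group at C4 and the ether oxygen at C6. Ring B carries the ether oxygen at C1', a hydroxymethyl group at C2', a methoxy group at C4' and a prenyl ether at C6'. The sensitive groups are the prenyl ether (acid, hydrogenation, heat), the benzylic alcohol and the free phenol beside the only ester. The synthesis is hard for two reasons. Three of the four positions ortho to the ether oxygen are substituted, so joining two finished rings by carbon-oxygen coupling is unattractive. Ring B also holds three oxygens of three different kinds that must be told apart. The strategy rests on the 1,3 relationship of the C4' and C6' oxygens, with C1' next to C6' and C2' next to C1': this is the pattern of a 4,5-disubstituted cyclohexane-1,3-dione. Ring B can therefore be grown on the ether oxygen of ring A as a saturated dione whose two carbonyls are chemically different, and aromatised late. The sp3 centres that appear at C1' and C2' disappear on aromatisation and need no control.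

## Retrosynthetic reasoning

The last bond cut is the O-Si bond of silyl ether 18. The benzylic alcohol is kept masked to the end, so that a single mild desilylation gives 19 with the prenyl ether and the ester untouched.

Next the C6'-O-allyl bond of 18 is cut, which leads to phenol 16 and prenyl bromide 17. The prenyl group goes on late because it is the most fragile group of the target. The forward alkylation must choose the free ring B phenol over the ring A phenol, which is tied up in a hydrogen bond to the ester.

The ester O-CH3 bond of 16 is cut to give hydroxy acid 15. The ester is introduced only after ring B is aromatic: as long as C1' is an enolisable sp3 carbon, an ester ortho to the ether oxygen would invite a five-membered ring closure, which a carboxylate cannot undergo.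

Ring B of 15 is then taken back by one oxidation level to the 3-methoxycyclohexenone 12, through the silyl dienol ether 13 and the dienone 14. This leaves only a dehydrogenation to be done on a ring that already carries every substituent in place.

The C4'-O-CH3 enol ether bond of 12 is cut to give dione 11. Here the three ring B oxygens are differentiated: C6' is flanked by the aryloxy carbon, C4' by two methylenes, so the ether can be placed at C4' and C6' later emerges as the phenol to be prenylated.

The key disconnection cuts C1'-C2' and C4'-C5' of 11, through the open-chain adduct 10, to the aryloxyacetone acid 5 and the silyloxy crotonate 9. Both bonds are enolate bonds, and the cut divides ring B into two three-carbon pieces. The hindered diaryl ether is never made by coupling, since the ether oxygen is already attached to ring A in 5. The forward step must send the oxygen-bearing methylene of 5 to the beta carbon of 9 and then close the ring from the methyl group.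

Acid 5 is traced back through benzyl ester 4 to the dihydroxy ester 2 and chloroacetone 3, and 2 to the symmetrical acid 1. The O-CH2 bond is cut because the two phenols of 2 are equivalent. The carboxyl mask is one that comes off by hydrogenolysis, so that no base meets the aryloxyacetone before the key step.

Crotonate 9 is cut at O-Si to alcohol 8, and 8 at its double bond to glycolaldehyde dimer 6 and phosphorane 7. This is a two-step route to the acceptor from commercial materials.

## Alternatives that were turned down

Alternative 1: The O-C6 bond and the C1-carboxyl bond of ring A are cut together. In the forward sense, fluoride releases the aryne A4 from the silylaryl triflate A3. The potassium salt of the ring B phenol A2 adds at C6, and the resulting C1 aryl anion is carboxylated and then O-methylated to give A1. Removal of the acetal and the silyl group would finish the synthesis.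
- For: it is convergent, both rings are aromatic from the start, and the hindered ether and the ester are made in one operation. The regiochemistry of addition is sound, since the anion forms next to the inductively stabilising acetal oxygen. On convergence it is stronger than the chosen route.
- Against: the aryl anion sits between two ortho oxygens and is protonated by any proton source faster than it is carboxylated, which gives the plain diaryl ether. The phenoxide of A2 is di-ortho-substituted, is a sluggish nucleophile and is itself carboxylated reversibly at oxygen. The prenyl alkene of A2 can undergo an ene reaction with A4.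
- Step economy: A2 and A3 each need several steps, and making A2 only moves the problem of three different ring B oxygens into the fragment synthesis.
- In its place the chosen route offers cheap acyclic inputs, a built-in differentiation of the ring B oxygens, and a key step that is a classical carbonyl condensation and not a three-component trapping of an aryne.

Alternative 2: Ring B is cut at C5'-C6', C3'-C4' and C1'-C6', and further at C2'-C3'. Irradiation of the diazoketone A6 causes a Wolff rearrangement to the vinylketene A8. A8 combines with methoxyacetylene A7 by [2+2] addition, four-electron ring opening and six-electron ring closure to give the phenol A5.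
- For: ring B is born aromatic, with the C6' phenol free and the C4' methoxy group placed without ambiguity by A7. No dehydrogenation and no regiochemical question about the two oxygens remains; on this point it is stronger than the chosen route.
- Against: A6 is a diazomethyl ketone of a beta-aryloxy enone and needs several steps, with hazardous diazo chemistry, from a protected ring A phenol. A7 is volatile and unstable and has to be used in excess. The electron-rich A8 can dimerise, and the geometry of its aryloxy-bearing terminus affects the final ring closure. Ring A must carry a protecting group that is removed later.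
- Step economy: the route is clearly longer than the chosen one.
- The chosen route accepts one aromatisation and one regiochemical question at the enol ether stage, and in return uses only thermal flask chemistry with ordinary reagents.

Alternative 3: Ring A is cut at C1-C2 and C5-C6. The silyl ketene acetal diene A10 adds to the aryloxypropiolate A11. The adduct aromatises by loss of methanol and of the silyl group to give A9, the silyl ether of the target.
- For: ring A appears with its full substitution pattern and free phenol in one step, and only a desilylation follows. The regiochemistry is matched, because the nucleophilic diene terminus meets the alkyne carbon beta to the ester. In step economy after the key step this is the strongest of all the strategies, including the chosen one.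
- Against: A11 is an ynol ether ester that has to be made from the di-ortho-substituted phenol A2. Such aryloxy alkynoates are prone to a second nucleophilic addition and to hydration. The aryloxy donor lowers the dienophilicity, so heating is needed, and at that temperature the aryl prenyl ether can undergo Claisen rearrangement.
- Step economy: A2 again has to be built with three distinct oxygens, so the short endgame is paid for by a long fragment synthesis.
- The chosen route has a longer endgame but draws the whole of ring B from two simple three-carbon pieces.

Key step: step 6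

Remark on the chemistry: compounds 10 to 13 carry sp3 centres at C1' and/or C2' and are handled as racemic mixtures of diastereomers, since both centres become sp2 in step 8.

## Route

Step 1
Reactants: 1 2,6-dihydroxy-4-methylbenzoic acid
Product: 2 benzyl 2,6-dihydroxy-4-methylbenzoate
Conditions: BnBr (1.05 equiv), KHCO3 (1.2 equiv), DMF, rt
Reagents that add atoms: benzyl bromide, BrCc1ccccc1
Why: SN2 alkylation of the carboxylate; hydrogencarbonate deprotonates only the acid, the two hydrogen-bonded phenols stay protonated, and room temperature avoids decarboxylation.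

Step 2
Reactants: 2 benzyl 2,6-dihydroxy-4-methylbenzoate; 3 chloroacetone
Product: 4 benzyl 2-hydroxy-4-methyl-6-(2-oxopropoxy)benzoate
Conditions: 3 (1.05 equiv), K2CO3 (1.1 equiv), KI (cat.), acetone, 50 °C
Reagents that add atoms: none
Why: Williamson ether synthesis with in situ halide exchange; the two phenols of 2 are equivalent, and after the first alkylation the remaining one is locked in a hydrogen bond to the ester carbonyl, so a second alkylation should be slow when base and halide are limited.

Step 3
Reactants: 4 benzyl 2-hydroxy-4-methyl-6-(2-oxopropoxy)benzoate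
Product: 5 2-hydroxy-4-methyl-6-(2-oxopropoxy)benzoic acid
Conditions: H2 (1 atm), Pd/C (10% palladium on carbon), EtOAc, rt
Reagents that add atoms: none
Why: Hydrogenolysis of the benzyl ester; the conditions are neutral, so no enolate of the aryloxyacetone is formed next to an ester, and the ketone and the aryl ether are not reduced at atmospheric pressure.

Step 4
Reactants: 6 glycolaldehyde dimer (1,4-dioxane-2,5-diol); 7 methyl (triphenylphosphoranylidene)acetate
Product: 8 methyl (E)-4-hydroxybut-2-enoate
Conditions: THF, 65 °C
Reagents that add atoms: none
Why: Wittig olefination; the dimer is in equilibrium with the free hydroxy aldehyde, and the stabilised ylide in an aprotic solvent should give mainly the E alkene (the geometry is lost later in any case).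

Step 5
Reactants: 8 methyl (E)-4-hydroxybut-2-enoate
Product: 9 methyl (E)-4-{[tri(propan-2-yl)silyl]oxy}but-2-enoate
Conditions: iPr3SiCl, imidazole, CH2Cl2, 0 °C to rt
Reagents that add atoms: chlorotri(propan-2-yl)silane, CC(C)[Si](Cl)(C(C)C)C(C)C
Why: Silylation of a primary alcohol; the triisopropylsilyl ether is chosen because it should withstand the alkoxide of step 6 and the mild acid of step 7.

Step 6
Reactants: 5 2-hydroxy-4-methyl-6-(2-oxopropoxy)benzoic acid; 9 methyl (E)-4-{[tri(propan-2-yl)silyl]oxy}but-2-enoate
Product: 11 2-hydroxy-4-methyl-6-{[2,4-dioxo-6-({[tri(propan-2-yl)silyl]oxy}methyl)cyclohexyl]oxy}benzoic acid (mixture of diastereomers), via Michael adduct 10 (not isolated)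
Conditions: KOtBu (4.2 equiv), THF/DMF, -10 °C to rt; then cold 1 M HCl to pH 3
Reagents that add atoms: none
Why: This is a Michael-Claisen annulation, the known consecutive Michael addition and Claisen condensation of a substituted acetone with an unsaturated ester to a cyclohexane-1,3-dione. After the carboxyl group and the phenol of 5 are deprotonated, further base enolises the ketone towards the oxygen-bearing methylene, whose C-H is the more acidic one because of the inductive pull of the ether oxygen, and this enolate adds to the beta carbon of 9 to form C1'-C2' and the ester enolate of 10. Proton exchange moves the charge to the methyl group, which attacks the ester carbonyl in a 6-(enolexo)-exo-trig closure that forms C4'-C5' and expels methoxide; closure from C1' would need a four-membered ring. Deprotonation of the new 1,3-dione, which is far more acidic than tert-butanol, makes the sequence irreversible and pulls the reversible Michael step forward. The two new sp3 centres C1' and C2' arise without control, C1' being epimerisable next to the carbonyl so that the trans isomer should dominate, and both are erased in step 8. The regioselectivity that is needed (addition through the oxygen-bearing carbon and not through the methyl group, which would lead to a 2-aryloxy dione) rests on this acidity difference and on the known preference of substituted acetones in this annulation. The chemoselectivity rests on ring A being a carboxylate: the C1' carbanion has no ester ortho to the ether oxygen to attack, so the five-membered benzofuranone closure is shut off. A near-stoichiometric amount of 9 limits a second Michael addition of the dione enolate.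

Step 7
Reactants: 11 2-hydroxy-4-methyl-6-{[2,4-dioxo-6-({[tri(propan-2-yl)silyl]oxy}methyl)cyclohexyl]oxy}benzoic acid
Product: 12 2-hydroxy-6-{[4-methoxy-2-oxo-6-({[tri(propan-2-yl)silyl]oxy}methyl)cyclohex-3-en-1-yl]oxy}-4-methylbenzoic acid
Conditions: MeOH, camphorsulfonic acid (10 mol%), 3 Å molecular sieves, rt
Reagents that add atoms: methanol, CO
Why: Acid-catalysed enol etherification of a cyclic 1,3-dione under reversible conditions. The ether should settle on C4', which lies between two methylenes; an ether at C6' would crowd the aryloxy carbon and would put the electron-poor end of the vinylogous ester next to the electron-withdrawing aryloxy group. The di-ortho-substituted acid should not esterify and the silyl ether should survive the mild acid.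

Step 8
Reactants: 12 2-hydroxy-6-{[4-methoxy-2-oxo-6-({[tri(propan-2-yl)silyl]oxy}methyl)cyclohex-3-en-1-yl]oxy}-4-methylbenzoic acid
Product: 15 2-hydroxy-6-[2-hydroxy-4-methoxy-6-({[tri(propan-2-yl)silyl]oxy}methyl)phenoxy]-4-methylbenzoic acid, via tris(trimethylsilyl) dienol ether 13 (not isolated), via silylated cyclohexadienone 14 (not isolated)
Conditions: LiN(iPr)2 (3.3 equiv), THF, -78 °C; Me3SiCl (3.5 equiv); then Pd(OAc)2 (1.1 equiv), MeCN, rt; dilute aq. HCl work-up
Reagents that add atoms: none
Why: Saegusa-Ito oxidation, a known way to aromatise 3-alkoxycyclohexenones: after the carboxyl group and the phenol, the amide base deprotonates the vinylogous ester on its ketone side and silylation gives 13. Divalent palladium adds to C1' on the face away from the silyloxymethyl group, which is the face of the C2'-H, so that syn beta-hydride elimination gives dienone 14 and zerovalent palladium; 14 tautomerises to the phenol and the work-up cleaves the silyl ester and the aryl silyl ether. Enolisation towards C3' would lead to the same phenol, and ring A is still a carboxylate while the C1' enolate exists.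

Step 9
Reactants: 15 2-hydroxy-6-[2-hydroxy-4-methoxy-6-({[tri(propan-2-yl)silyl]oxy}methyl)phenoxy]-4-methylbenzoic acid
Product: 16 methyl 2-hydroxy-6-[2-hydroxy-4-methoxy-6-({[tri(propan-2-yl)silyl]oxy}methyl)phenoxy]-4-methylbenzoate
Conditions: Me3SiCHN2 (1.1 equiv), toluene/MeOH, 0 °C
Reagents that add atoms: (trimethylsilyl)diazomethane, C[Si](C)(C)C=[N+]=[N-]
Why: O-methylation of the carboxylic acid by the methyldiazonium ion formed from the reagent and methanol; the acid is far more acidic than either phenol, so only it should react with a slight excess at 0 °C. The ester is safe now because C1' is aromatic and can no longer attack it.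

Step 10
Reactants: 16 methyl 2-hydroxy-6-[2-hydroxy-4-methoxy-6-({[tri(propan-2-yl)silyl]oxy}methyl)phenoxy]-4-methylbenzoate; 17 prenyl bromide (1-bromo-3-methylbut-2-ene)
Product: 18 methyl 2-hydroxy-6-[4-methoxy-2-(3-methylbut-2-enyloxy)-6-({[tri(propan-2-yl)silyl]oxy}methyl)phenoxy]-4-methylbenzoate
Conditions: 17 (1.05 equiv), K2CO3 (1.2 equiv), acetone, rt
Reagents that add atoms: none
Why: Williamson etherification; the ring B phenol is free, while the ring A phenol is held in a hydrogen bond to the ester carbonyl and should not be alkylated at room temperature with a limiting amount of 17.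

Step 11
Reactants: 18 methyl 2-hydroxy-6-[4-methoxy-2-(3-methylbut-2-enyloxy)-6-({[tri(propan-2-yl)silyl]oxy}methyl)phenoxy]-4-methylbenzoate
Product: 19 methyl 2-hydroxy-6-[2-(hydroxymethyl)-4-methoxy-6-(3-methylbut-2-enyloxy)phenoxy]-4-methylbenzoate
Conditions: Bu4NF, AcOH, THF, 0 °C to rt
Reagents that add atoms: none
Why: Fluoride-mediated cleavage of the silyl ether; acetic acid buffers the alkoxide, so the methyl ester and the prenyl ether should stay untouched.

## Compound list

1 | 2,6-dihydroxy-4-methylbenzoic acid | Cc1cc(O)c(C(O)=O)c(O)c1 | starting material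
2 | benzyl 2,6-dihydroxy-4-methylbenzoate | Cc1cc(O)c(C(=O)OCc2ccccc2)c(O)c1 | intermediate
3 | chloroacetone | CC(=O)CCl | starting material
4 | benzyl 2-hydroxy-4-methyl-6-(2-oxopropoxy)benzoate | Cc1cc(O)c(C(=O)OCc2ccccc2)c(OCC(C)=O)c1 | intermediate
5 | 2-hydroxy-4-methyl-6-(2-oxopropoxy)benzoic acid | Cc1cc(O)c(C(O)=O)c(OCC(C)=O)c1 | intermediate
6 | glycolaldehyde dimer (1,4-dioxane-2,5-diol, mixture of stereoisomers) | OC1COC(O)CO1 | starting material
7 | methyl (triphenylphosphoranylidene)acetate | COC(=O)C=P(c1ccccc1)(c1ccccc1)c1ccccc1 | starting material
8 | methyl (E)-4-hydroxybut-2-enoate | COC(=O)/C=C/CO | intermediate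
9 | methyl (E)-4-{[tri(propan-2-yl)silyl]oxy}but-2-enoate | COC(=O)/C=C/CO[Si](C(C)C)(C(C)C)C(C)C | intermediate
10 | 2-hydroxy-6-{[6-methoxy-2,6-dioxo-4-({[tri(propan-2-yl)silyl]oxy}methyl)hexan-3-yl]oxy}-4-methylbenzoic acid (Michael adduct, present as its potassium salt, not isolated, mixture of diastereomers) | Cc1cc(O)c(C(O)=O)c(OC(C(C)=O)C(CO[Si](C(C)C)(C(C)C)C(C)C)CC(=O)OC)c1 | intermediate
11 | 2-hydroxy-4-methyl-6-{[2,4-dioxo-6-({[tri(propan-2-yl)silyl]oxy}methyl)cyclohexyl]oxy}benzoic acid (mixture of diastereomers) | Cc1cc(O)c(C(O)=O)c(OC2C(CO[Si](C(C)C)(C(C)C)C(C)C)CC(=O)CC2=O)c1 | intermediate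
12 | 2-hydroxy-6-{[4-methoxy-2-oxo-6-({[tri(propan-2-yl)silyl]oxy}methyl)cyclohex-3-en-1-yl]oxy}-4-methylbenzoic acid (mixture of diastereomers) | Cc1cc(O)c(C(O)=O)c(OC2C(CO[Si](C(C)C)(C(C)C)C(C)C)CC(OC)=CC2=O)c1 | intermediate
13 | trimethylsilyl 2-{[4-methoxy-2-(trimethylsilyloxy)-6-({[tri(propan-2-yl)silyl]oxy}methyl)cyclohexa-1,3-dien-1-yl]oxy}-4-methyl-6-(trimethylsilyloxy)benzoate (racemic, not isolated) | C[Si](C)(C)OC(=O)c1c(O[Si](C)(C)C)cc(C)cc1OC1=C(O[Si](C)(C)C)C=C(OC)CC1CO[Si](C(C)C)(C(C)C)C(C)C | intermediate
14 | trimethylsilyl 2-{[4-methoxy-6-oxo-2-({[tri(propan-2-yl)silyl]oxy}methyl)cyclohexa-1,4-dien-1-yl]oxy}-4-methyl-6-(trimethylsilyloxy)benzoate (not isolated) | C[Si](C)(C)OC(=O)c1c(O[Si](C)(C)C)cc(C)cc1OC1=C(CO[Si](C(C)C)(C(C)C)C(C)C)CC(OC)=CC1=O | intermediate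
15 | 2-hydroxy-6-[2-hydroxy-4-methoxy-6-({[tri(propan-2-yl)silyl]oxy}methyl)phenoxy]-4-methylbenzoic acid | Cc1cc(O)c(C(O)=O)c(Oc2c(CO[Si](C(C)C)(C(C)C)C(C)C)cc(OC)cc2O)c1 | intermediate
16 | methyl 2-hydroxy-6-[2-hydroxy-4-methoxy-6-({[tri(propan-2-yl)silyl]oxy}methyl)phenoxy]-4-methylbenzoate | COC(=O)c1c(O)cc(C)cc1Oc1c(CO[Si](C(C)C)(C(C)C)C(C)C)cc(OC)cc1O | intermediate
17 | prenyl bromide (1-bromo-3-methylbut-2-ene) | CC(C)=CCBr | starting material
18 | methyl 2-hydroxy-6-[4-methoxy-2-(3-methylbut-2-enyloxy)-6-({[tri(propan-2-yl)silyl]oxy}methyl)phenoxy]-4-methylbenzoate | COC(=O)c1c(O)cc(C)cc1Oc1c(CO[Si](C(C)C)(C(C)C)C(C)C)cc(OC)cc1OCC=C(C)C | intermediate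
19 | methyl 2-hydroxy-6-[2-(hydroxymethyl)-4-methoxy-6-(3-methylbut-2-enyloxy)phenoxy]-4-methylbenzoate | COC(=O)c1c(O)cc(C)cc1Oc1c(CO)cc(OC)cc1OCC=C(C)C | target

## Step count and risk

Total step count: 11. Longest linear sequence: 9 steps (steps 1, 2, 3, 6, 7, 8, 9, 10, 11 from 1); the crotonate branch (steps 4 and 5) joins at step 6.

Steps least certain to work:

**Step 6 (key step).** The donor is a hindered, multiply charged enolate, so the Michael addition may be slow. Meanwhile base can deprotonate 9 at its gamma carbon and isomerise it to a silyl enol ether, or the ketone of 5 can condense with itself; addition through the methyl group would give the wrong dione. The fallback replaces the acceptor by a doubly activated one that adds faster and at lower temperature. It sets out from 9 and 5 and returns at 11.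
- Ozonolysis of 9 (O3, CH2Cl2, -78 °C; then Me2S) gives 2-{[tri(propan-2-yl)silyl]oxy}acetaldehyde F1.
- Knoevenagel condensation of F1 with dimethyl malonate (TiCl4, pyridine, THF, 0 °C) gives dimethyl 2-(2-{[tri(propan-2-yl)silyl]oxy}ethylidene)propanedioate F2.
- F2 and the potassium salt of 5 (KOtBu, THF/DMF, -40 °C to rt) undergo the same Michael addition at C1' and Claisen closure from the methyl group onto one ester. This gives 2-hydroxy-6-{[5-(methoxycarbonyl)-2,4-dioxo-6-({[tri(propan-2-yl)silyl]oxy}methyl)cyclohexyl]oxy}-4-methylbenzoic acid F3.
- Saponification of the beta-keto ester of F3 and decarboxylation (LiOH, aqueous THF; then pH 3, 50 °C) lead back to 11.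

**Step 7.** Enol ether formation may be poorly regioselective, giving the ether at C6' as well as at C4', or the silyl ether may be lost in acid and the free alcohol may form a bridged ketal. The fallback fixes the regiochemistry through ring A; it sets out from 11 and returns at 16, bypassing steps 7 to 9.
- Activation of the acid of 11 (EDC hydrochloride, CH2Cl2, rt) lets the dione enol oxygen at C6', the only one within reach, close a seven-membered enol lactone. The product is 1-hydroxy-3-methyl-6-({[tri(propan-2-yl)silyl]oxy}methyl)-6,7-dihydro-5aH-dibenzo[b,e][1,4]dioxepine-8,11-dione F4.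
- Dehydrogenation of F4 (DDQ, 1,4-dioxane, 80 °C) gives the depsidone 1,8-dihydroxy-3-methyl-6-({[tri(propan-2-yl)silyl]oxy}methyl)-11H-dibenzo[b,e][1,4]dioxepin-11-one F5, in which only the C4' oxygen is a free, unchelated phenol.
- Methylation of F5 (MeI, K2CO3, acetone, rt) gives 1-hydroxy-8-methoxy-3-methyl-6-({[tri(propan-2-yl)silyl]oxy}methyl)-11H-dibenzo[b,e][1,4]dioxepin-11-one F6.
- Methanolysis of the aryl ester of F6 (NaOMe, MeOH, 0 °C) opens the lactone to the methyl ester and the C6' phenol, which is 16.

**Step 8.** Formation of the trianion and its silylation may be incomplete, the oxidation at the fully substituted C1' may be slow so that hydrolysis returns 12, or the electron-rich phenol formed may be oxidised further. The fallback avoids enolate and palladium chemistry. It sets out from 12 and returns at 15: heating 12 with DDQ in 1,4-dioxane at 80 to 100 °C should dehydrogenate the enone by hydride abstraction from its neutral dienol, and tautomerisation should give 15 directly.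

**Step 2.** Alkylation may run on to the bis-ether, or chloroacetone may be consumed by self-condensation, so that 4 is obtained only in a mixture. The fallback enforces mono-alkylation by tying one phenol to the acid and carries the ketone as an alkene through the basic unmasking. It sets out from 1 and returns at 5.
- 1 with acetone, trifluoroacetic acid and trifluoroacetic anhydride gives 5-hydroxy-2,2,7-trimethyl-4H-1,3-benzodioxin-4-one F7.
- Alkylation of F7 with 3-chloro-2-methylprop-1-ene (K2CO3, KI, DMF, 60 °C) gives 2,2,7-trimethyl-5-(2-methylprop-2-enyloxy)-4H-1,3-benzodioxin-4-one F8.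
- Hydrolysis of F8 (KOH, DMSO/water, 60 °C; then acid) gives 2-hydroxy-4-methyl-6-(2-methylprop-2-enyloxy)benzoic acid F9.
- Oxidative cleavage of the alkene of F9 (OsO4 cat., NaIO4, 2,6-lutidine, dioxane/water) gives 5.

## Further compounds

F1 | step 6 | 2-{[tri(propan-2-yl)silyl]oxy}acetaldehyde | CC(C)[Si](OCC=O)(C(C)C)C(C)C
F2 | step 6 | dimethyl 2-(2-{[tri(propan-2-yl)silyl]oxy}ethylidene)propanedioate | COC(=O)C(=CCO[Si](C(C)C)(C(C)C)C(C)C)C(=O)OC
F3 | step 6 | 2-hydroxy-6-{[5-(methoxycarbonyl)-2,4-dioxo-6-({[tri(propan-2-yl)silyl]oxy}methyl)cyclohexyl]oxy}-4-methylbenzoic acid (mixture of diastereomers) | Cc1cc(O)c(C(O)=O)c(OC2C(CO[Si](C(C)C)(C(C)C)C(C)C)C(C(=O)OC)C(=O)CC2=O)c1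
F4 | step 7 | 1-hydroxy-3-methyl-6-({[tri(propan-2-yl)silyl]oxy}methyl)-6,7-dihydro-5aH-dibenzo[b,e][1,4]dioxepine-8,11-dione (mixture of diastereomers) | Cc1cc(O)c2C(=O)OC3=CC(=O)CC(CO[Si](C(C)C)(C(C)C)C(C)C)C3Oc2c1
F5 | step 7 | 1,8-dihydroxy-3-methyl-6-({[tri(propan-2-yl)silyl]oxy}methyl)-11H-dibenzo[b,e][1,4]dioxepin-11-one | Cc1cc(O)c2C(=O)Oc3cc(O)cc(CO[Si](C(C)C)(C(C)C)C(C)C)c3Oc2c1
F6 | step 7 | 1-hydroxy-8-methoxy-3-methyl-6-({[tri(propan-2-yl)silyl]oxy}methyl)-11H-dibenzo[b,e][1,4]dioxepin-11-one | Cc1cc(O)c2C(=O)Oc3cc(OC)cc(CO[Si](C(C)C)(C(C)C)C(C)C)c3Oc2c1
F0 | step 8 | none | none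
F7 | step 2 | 5-hydroxy-2,2,7-trimethyl-4H-1,3-benzodioxin-4-one | Cc1cc(O)c2C(=O)OC(C)(C)Oc2c1
F8 | step 2 | 2,2,7-trimethyl-5-(2-methylprop-2-enyloxy)-4H-1,3-benzodioxin-4-one | Cc1cc(OCC(C)=C)c2C(=O)OC(C)(C)Oc2c1
F9 | step 2 | 2-hydroxy-4-methyl-6-(2-methylprop-2-enyloxy)benzoic acid | Cc1cc(O)c(C(O)=O)c(OCC(C)=C)c1
A1 | alternative 1 | methyl 2-[2-({[tert-butyl(dimethyl)silyl]oxy}methyl)-4-methoxy-6-(3-methylbut-2-enyloxy)phenoxy]-6-(methoxymethoxy)-4-methylbenzoate | COCOc1cc(C)cc(Oc2c(CO[Si](C)(C)C(C)(C)C)cc(OC)cc2OCC=C(C)C)c1C(=O)OC
A2 | alternative 1 | 2-({[tert-butyl(dimethyl)silyl]oxy}methyl)-4-methoxy-6-(3-methylbut-2-enyloxy)phenol | Oc1c(CO[Si](C)(C)C(C)(C)C)cc(OC)cc1OCC=C(C)C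
A3 | alternative 1 | 3-(methoxymethoxy)-5-methyl-2-(trimethylsilyl)phenyl trifluoromethanesulfonate | COCOc1cc(C)cc(OS(=O)(=O)C(F)(F)F)c1[Si](C)(C)C
A4 | alternative 1 | 3-(methoxymethoxy)-5-methylbenzyne | COCOC1=CC(C)=CC#C1
A5 | alternative 2 | methyl 2-[2-hydroxy-4-methoxy-6-({[tri(propan-2-yl)silyl]oxy}methyl)phenoxy]-6-(methoxymethoxy)-4-methylbenzoate | COCOc1cc(C)cc(Oc2c(CO[Si](C(C)C)(C(C)C)C(C)C)cc(OC)cc2O)c1C(=O)OC
A6 | alternative 2 | methyl 2-{[4-diazo-3-oxo-2-({[tri(propan-2-yl)silyl]oxy}methyl)but-1-enyl]oxy}-6-(methoxymethoxy)-4-methylbenzoate (alkene geometry not fixed) | COCOc1cc(C)cc(OC=C(CO[Si](C(C)C)(C(C)C)C(C)C)C(=O)C=[N+]=[N-])c1C(=O)OC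
A7 | alternative 2 | methoxyacetylene | COC#C
A8 | alternative 2 | methyl 2-(methoxymethoxy)-4-methyl-6-{[4-oxo-2-({[tri(propan-2-yl)silyl]oxy}methyl)buta-1,3-dienyl]oxy}benzoate (vinylketene) | COCOc1cc(C)cc(OC=C(CO[Si](C(C)C)(C(C)C)C(C)C)C=C=O)c1C(=O)OC
A9 | alternative 3 | methyl 2-[2-({[tert-butyl(dimethyl)silyl]oxy}methyl)-4-methoxy-6-(3-methylbut-2-enyloxy)phenoxy]-6-hydroxy-4-methylbenzoate | COC(=O)c1c(O)cc(C)cc1Oc1c(CO[Si](C)(C)C(C)(C)C)cc(OC)cc1OCC=C(C)C
A10 | alternative 3 | 1-methoxy-3-methyl-1-(trimethylsilyloxy)buta-1,3-diene | COC(O[Si](C)(C)C)=CC(C)=C
A11 | alternative 3 | methyl 3-[2-({[tert-butyl(dimethyl)silyl]oxy}methyl)-4-methoxy-6-(3-methylbut-2-enyloxy)phenoxy]prop-2-ynoate | COC(=O)C#COc1c(CO[Si](C)(C)C(C)(C)C)cc(OC)cc1OCC=C(C)C
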